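## Retrosynthetic overview
1. Target ⇒ tri-O-benzyl (E)-enone (one operation saturates the C=C and removes three benzyl ethers) ⇒ β-hydroxy ketone (dehydration).
2. Key disconnection C2–C3: intermolecular aldol addition of the lithium enolate of 2,6-bis(benzyloxy)acetophenone to 7-[4-(benzyloxy)-3-methoxyphenyl]heptanal.
3. The heptanal ⇒ saturated alcohol ⇒ styrenyl alcohol/acid ⇒ Wittig disconnection C6=C7: O-benzylvanillin + C6 phosphonium salt from 6-bromohexanoic acid.
4. The protected acetophenone ⇒ 2',6'-dihydroxyacetophenone (double O-benzylation).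
5. No ring is formed. Both benzene rings are bought intact, in O-benzylvanillin and in the acetophenone.

Assumption: the target has no stereocentre and no stereogenic double bond, so it is one achiral compound. The two Wittig-derived alkenes are E/Z mixtures and the aldol adduct and its mesylate are racemic, so their SMILES carry no descriptor there, and all these elements are erased before the target.

## Route

Step 1
Reactants: 1 6-bromohexanoic acid
Product: 2 (5-carboxypentyl)triphenylphosphonium bromide
Conditions: PPh3 (1.05 equiv), MeCN, reflux, 36 h; precipitate with Et2O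
Reagents that add atoms: triphenylphosphine, c1ccc(cc1)P(c1ccccc1)c1ccccc1
Why: SN2 quaternisation of PPh3 by an unhindered primary bromide (phosphonium salt formation) is clean, the free acid is a spectator, and the salt crystallises.

Step 2
Reactants: 2 (5-carboxypentyl)triphenylphosphonium bromide; 3 4-(benzyloxy)-3-methoxybenzaldehyde (O-benzylvanillin)
Product: 5 7-[4-(benzyloxy)-3-methoxyphenyl]hept-6-enoic acid (E/Z mixture), via potassium ylide carboxylate 4 (not isolated)
Conditions: 2 (1.3 equiv), KOtBu (2.6 equiv), THF, 0 °C → rt, 1 h; then 3 (1.0 equiv), 0 °C → rt, 4 h; H2O, toluene wash, 1 M HCl to pH 2–3, EtOAc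
Reagents that add atoms: potassium tert-butoxide, CC(C)(C)[O-].[K+] (supplies only the K+ of 4; nothing of it stays in 5)
Why: Wittig olefination of a non-enolisable aromatic aldehyde by the carboxylate ylide, where the acid product separates from Ph3PO by acid–base extraction and the E/Z ratio does not matter because the C=C is saturated in step 4.

Step 3
Reactants: 5 7-[4-(benzyloxy)-3-methoxyphenyl]hept-6-enoic acid
Product: 6 7-[4-(benzyloxy)-3-methoxyphenyl]hept-6-en-1-ol (E/Z mixture)
Conditions: LiAlH4 (2 equiv), THF, 0 °C → rt, 3 h; Fieser work-up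
Reagents that add atoms: none
Why: LiAlH4 hydride reduction takes the carboxylic acid straight to the primary alcohol and leaves the unactivated styrenyl C=C and the aryl ethers untouched.

Step 4
Reactants: 6 7-[4-(benzyloxy)-3-methoxyphenyl]hept-6-en-1-ol
Product: 7 7-[4-(benzyloxy)-3-methoxyphenyl]heptan-1-ol
Conditions: TsNHNH2 (6 equiv), DME, reflux, aq NaOAc (8 equiv) added over 4 h
Reagents that add atoms: none
Why: Diimide reduction delivers H2 in a concerted syn fashion to the non-polar C=C only, so unlike H2/Pd it cannot cleave the aryl benzyl ether, and it merges the E/Z mixture into one compound free of an acid-sensitive electron-rich styrene.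

Step 5
Reactants: 7 7-[4-(benzyloxy)-3-methoxyphenyl]heptan-1-ol
Product: 8 7-[4-(benzyloxy)-3-methoxyphenyl]heptanal
Conditions: Dess–Martin periodinane (1.2 equiv), CH2Cl2, 0 °C → rt, 1.5 h; aq Na2S2O3/NaHCO3 work-up; used promptly
Reagents that add atoms: none
Why: Dess–Martin oxidation stops at the aldehyde under near-neutral, non-aqueous conditions that the benzyl and methyl aryl ethers tolerate.

Step 6
Reactants: 9 1-(2,6-dihydroxyphenyl)ethan-1-one (2',6'-dihydroxyacetophenone)
Product: 10 1-[2,6-bis(benzyloxy)phenyl]ethan-1-one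
Conditions: BnBr (2.5 equiv), K2CO3 (4 equiv), DMF, 70 °C, 12 h
Reagents that add atoms: benzyl bromide, BrCc1ccccc1
Why: Double Williamson etherification in hot DMF with excess base also alkylates the second, hydrogen-bonded phenol, and masking both acidic OH groups allows clean enolate formation in step 7.

Step 7
Reactants: 10 1-[2,6-bis(benzyloxy)phenyl]ethan-1-one; 8 7-[4-(benzyloxy)-3-methoxyphenyl]heptanal
Product: 12 (±)-1-[2,6-bis(benzyloxy)phenyl]-9-[4-(benzyloxy)-3-methoxyphenyl]-3-hydroxynonan-1-one, via lithium enolate 11 (not isolated)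
Conditions: 10 (1.25 equiv), LDA (1.2 equiv, commercial solution), THF, −78 °C, 45 min; then 8 (1.0 equiv), −78 °C, 45 min; AcOH/THF quench at −78 °C
Reagents that add atoms: lithium diisopropylamide, CC(C)[N-]C(C)C.[Li+] (supplies only the Li+ of 11)
Why: In this directed crossed aldol addition the methyl ketone (α-hydrogens only on CH3) is fully converted to its lithium enolate before the enolisable aldehyde arrives at −78 °C, which avoids self-condensation, the cold acidic quench prevents retro-aldol, and the new C3 carbinol centre forms racemic and is destroyed in step 8.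

Step 8
Reactants: 12 (±)-1-[2,6-bis(benzyloxy)phenyl]-9-[4-(benzyloxy)-3-methoxyphenyl]-3-hydroxynonan-1-one
Product: 14 (E)-1-[2,6-bis(benzyloxy)phenyl]-9-[4-(benzyloxy)-3-methoxyphenyl]non-2-en-1-one, via β-mesyloxy ketone 13 (not isolated)
Conditions: MsCl (1.5 equiv), Et3N (5 equiv), CH2Cl2, 0 °C → rt, 3 h
Reagents that add atoms: methanesulfonyl chloride, CS(=O)(=O)Cl (mesyl group of 13 only; lost again on the way to 14)
Why: Mesylation followed by E1cB elimination with excess Et3N gives the conjugated, thermodynamically favoured (E)-enone under mild non-aqueous conditions that avoid retro-aldol cleavage.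

Step 9
Reactants: 14 (E)-1-[2,6-bis(benzyloxy)phenyl]-9-[4-(benzyloxy)-3-methoxyphenyl]non-2-en-1-one
Product: 15 1-(2,6-dihydroxyphenyl)-9-(4-hydroxy-3-methoxyphenyl)nonan-1-one (target)
Conditions: H2 (1 atm), 10% Pd/C (10 wt%), EtOAc/EtOH (1:1), rt, 8–16 h, stopped when TLC shows full conversion
Reagents that add atoms: none
Why: Catalytic hydrogenation saturates the enone C=C and hydrogenolyses the three aryl benzyl ethers, while the aryl methyl ether is inert and the di-ortho-substituted, finally doubly hydrogen-bonded ketone is not reduced at 1 atm, and no stereocentre is created.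

## Compound list
1 | 6-bromohexanoic acid | OC(=O)CCCCCBr | starting material
2 | (5-carboxypentyl)triphenylphosphonium bromide | OC(=O)CCCCC[P+](c1ccccc1)(c1ccccc1)c1ccccc1.[Br-] | intermediate
3 | 4-(benzyloxy)-3-methoxybenzaldehyde | COc1cc(C=O)ccc1OCc1ccccc1 | starting material
4 | potassium 6-(triphenyl-λ5-phosphanylidene)hexanoate (ylide carboxylate) | [K+].[O-]C(=O)CCCCC=P(c1ccccc1)(c1ccccc1)c1ccccc1 | intermediate (not isolated)
5 | 7-[4-(benzyloxy)-3-methoxyphenyl]hept-6-enoic acid, E/Z mixture | COc1cc(C=CCCCCC(=O)O)ccc1OCc1ccccc1 | intermediate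
6 | 7-[4-(benzyloxy)-3-methoxyphenyl]hept-6-en-1-ol, E/Z mixture | COc1cc(C=CCCCCCO)ccc1OCc1ccccc1 | intermediate
7 | 7-[4-(benzyloxy)-3-methoxyphenyl]heptan-1-ol | COc1cc(CCCCCCCO)ccc1OCc1ccccc1 | intermediate
8 | 7-[4-(benzyloxy)-3-methoxyphenyl]heptanal | COc1cc(CCCCCCC=O)ccc1OCc1ccccc1 | intermediate
9 | 1-(2,6-dihydroxyphenyl)ethan-1-one | CC(=O)c1c(O)cccc1O | starting material
10 | 1-[2,6-bis(benzyloxy)phenyl]ethan-1-one | CC(=O)c1c(OCc2ccccc2)cccc1OCc1ccccc1 | intermediate
11 | lithium 1-[2,6-bis(benzyloxy)phenyl]ethen-1-olate | [Li+].[O-]C(=C)c1c(OCc2ccccc2)cccc1OCc1ccccc1 | intermediate (not isolated)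
12 | (±)-1-[2,6-bis(benzyloxy)phenyl]-9-[4-(benzyloxy)-3-methoxyphenyl]-3-hydroxynonan-1-one | COc1cc(CCCCCCC(O)CC(=O)c2c(OCc3ccccc3)cccc2OCc2ccccc2)ccc1OCc1ccccc1 | intermediate
13 | (±)-1-[2,6-bis(benzyloxy)phenyl]-9-[4-(benzyloxy)-3-methoxyphenyl]-1-oxononan-3-yl methanesulfonate | COc1cc(CCCCCCC(OS(C)(=O)=O)CC(=O)c2c(OCc3ccccc3)cccc2OCc2ccccc2)ccc1OCc1ccccc1 | intermediate (not isolated)
14 | (E)-1-[2,6-bis(benzyloxy)phenyl]-9-[4-(benzyloxy)-3-methoxyphenyl]non-2-en-1-one | COc1cc(CCCCCC/C=C/C(=O)c2c(OCc3ccccc3)cccc2OCc2ccccc2)ccc1OCc1ccccc1 | intermediate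
15 | 1-(2,6-dihydroxyphenyl)-9-(4-hydroxy-3-methoxyphenyl)nonan-1-one | COc1cc(CCCCCCCCC(=O)c2c(O)cccc2O)ccc1O | target

## Step count and risks
Total step count: 9. Longest linear sequence: 8 steps (1 → 2 → 5 → 6 → 7 → 8 → 12 → 14 → 15). Step 6 is the one-step side branch.

**Most likely to fail, first: step 7 (aldol).** The risks are proton exchange between enolate 11 and the enolisable aldehyde 8, and retro-aldol during work-up. The fallback sets out from 10 (partner 8 unchanged) and comes back to the route at 12. Compound 10 is soft-enolised with TMSOTf/Et3N (CH2Cl2, 0 °C) to {[1-(2,6-bis(benzyloxy)phenyl)ethenyl]oxy}trimethylsilane F1. This neutral nucleophile is added to 8 activated by BF3·OEt2 (CH2Cl2, −78 °C, Mukaiyama aldol). No base able to enolise 8 is then present, and the adduct is held as a boron aldolate until aqueous NaHCO3 work-up frees 12.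

**Second: step 9 (global hydrogenation).** One risk is over-reduction of the aryl ketone. The other is debenzylation running ahead of C=C reduction, followed by oxa-Michael closure to a 2-alkylchroman-4-one. The fallback sets out from 14 and comes back at 15, and it separates the two jobs:
- Conjugate reduction with Stryker's reagent ([(Ph3P)CuH]6, wet benzene, rt) gives 1-[2,6-bis(benzyloxy)phenyl]-9-[4-(benzyloxy)-3-methoxyphenyl]nonan-1-one F2.
- The three benzyl ethers are then removed without hydrogen by BCl3 (6 equiv) and pentamethylbenzene (9 equiv) in CH2Cl2 at −78 °C. The ketone and the aryl methyl ether persist under these conditions, and 15 is obtained.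

**Third: step 4 (diimide).** The risk is incomplete conversion of the 1,2-disubstituted styrene, because diimide also disproportionates. The fallback sets out from 6 and comes back at 7 by giving up chemoselectivity:
- H2 and Pd/C in EtOH saturate the alkene and cleave the benzyl ether, giving 4-(7-hydroxyheptyl)-2-methoxyphenol F3.
- The phenol alone is re-benzylated with BnBr (1.05 equiv) and K2CO3 in refluxing acetone to give 7. Carbonate does not deprotonate the aliphatic OH.

## Further compounds
F1 | step 7 | {[1-(2,6-bis(benzyloxy)phenyl)ethenyl]oxy}trimethylsilane | C=C(O[Si](C)(C)C)c1c(OCc2ccccc2)cccc1OCc1ccccc1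
F2 | step 9 | 1-[2,6-bis(benzyloxy)phenyl]-9-[4-(benzyloxy)-3-methoxyphenyl]nonan-1-one | COc1cc(CCCCCCCCC(=O)c2c(OCc3ccccc3)cccc2OCc2ccccc2)ccc1OCc1ccccc1
F3 | step 4 | 4-(7-hydroxyheptyl)-2-methoxyphenol | COc1cc(CCCCCCCO)ccc1O
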